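# Proposed synthesis of CNP0282937.2 by dearomatising [4+3] cycloaddition of 2‑methylfuran and radical three‑carbon ring expansion

## The problem

Germacranolide locants are used throughout: C1–C10 is the carbocycle, C11–C13 the lactone side chain (C12 carbonyl, C13 methylene), C14 the methyl on C10 and C15 the hydroxymethyl on C4. The target is a ten‑membered carbocycle spanned by an ether oxygen from C3 to C10. O–C3–C2–C1–C10 is therefore a tetrahydrofuran and C4–C9 the six‑carbon bridge of an 11‑oxabicyclo[6.2.1]undec‑4‑ene; C3 is a hemiketal and C10 a fully substituted carbon. The C4=C5 bond is trisubstituted with C3 and C6 cis, an α‑methylene γ‑lactone is cis‑fused at C6–C7 and C8 carries an isobutyrate, with C6–O, C7–C11 and C8–O all syn (3S,6S,7R,8R,10R). A synthesis has to create a medium ring that resists direct closure and place the alkene with the right geometry next to the hemiketal. C3 is slaved to C10 by the bridge, C7 can be slaved to C6 through the cis ring fusion and C8 can be set from C7; only C10 and C6, which are 1,5‑related and cannot control each other, need an external source of chirality. The hemiketal, the α‑methylene lactone, the allylic alcohol and any 8‑oxo‑6,12‑olide intermediate (a β‑acyloxy ketone) limit the use of base and nucleophiles late in the route. The feature that is exploited: O, C3, C2, C1, C10 together with C4, C8 and C9 are the atoms of an 8‑oxabicyclo[3.2.1]octan‑3‑one, the [4+3] cycloadduct of 2‑methylfuran, with C8 as carbonyl carbon and C4 as its α‑carbon. The target differs from it by the three‑carbon unit C5–C6–C7 inserted into the C4–C8 bond, and that unit with O6, C11 and C12 is a γ‑substituted butenolide.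

## Retrosynthesis

**C3–OH.** Target 24 is traced to its silyl ether 23 and this to the bridged ether 22 by removing the hemiketal oxygen. An ether bridgehead C–H is inert through all C–C bond‑forming steps, whereas a free hemiketal next to a β‑dicarbonyl unit would reopen by retro‑Claisen cleavage. In 22 the C3–H bond is the only one that is allylic and α to a dialkyl ether oxygen, so the forward step is a chemoselective hydride abstraction.

**Acyl, methylene and silyl groups.** 22 comes from alcohol 21 (isobutyrate last, so that no second ester is present when the lactone is enolised), 21 from lactone 18 (C13 added by aminomethylation and elimination) and 18 from diol 17. These cuts are ordered so that each reagent meets only one reactive site.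

**Redox at C15 and C8.** Diol 17 is traced to keto acid 15 and this to tert‑butyl ester 14. The C15 carboxyl is kept until here because it is needed as the radical‑stabilising group of the key step. One hydride reagent must then reduce the activated acid and the C8 ketone, the latter from the face opposite the lactone.

**C4=C5 and the ten‑membered ring (key disconnection).** In 14 the bond C4–C8 is re‑formed in the retrosynthetic sense, with C8 as a carbinol and C4 as an sp3 carbon. This gives tricyclic alcohol 12, which contains only five‑, six‑ and seven‑membered rings. Against a cut of C6–C7 or C1–C2 this avoids every ten‑membered ring closure. The forward reaction must cleave exactly the C4–C8 bond of 12 and leave a C4=C5 double bond.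

**C7–C8.** 12 is opened to keto butenolide 11. The cut is made here because a ketyl at C8 and the β‑carbon C7 of the butenolide are joined through a two‑atom tether. The five‑membered ring closure can then only give the cis‑fused lactone that the target has.

**C4–C5.** 11 is divided into β‑keto ester 8 and triflate 10, made from the butenolide alcohol 9, which brings C6 as a purchased stereocentre. The forward step is a C‑alkylation that must not touch the acidic γ‑hydrogen of the butenolide.

**The oxabicycle.** 8 comes from silyl enol ether 7 and diene 6. 6 is the [4+3] adduct of 2‑methylfuran 4 and the vinyl diazo ester 3, itself made from diazo keto ester 2 and tert‑butyl acetoacetate 1. One step turns the flat furan into the tetrahydrofuran of the target, with C10, its methyl group, the oxygen bridge, C8 as carbonyl and the ester carbon C15 on C4. The forward step must be enantioselective and place the ester‑bearing carbon next to the hydrogen‑bearing bridgehead.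

## Roads not taken

**Alternative 1:** the most obvious cut is C6–C7 together with the lactone C–O bond. The forward key step is an intramolecular Barbier or Nozaki–Hiyama–Kishi allylation of the (Z)‑enal bromide A1 to the macrocycle A2. It forms the ten‑membered ring and the lactone in one step, but between two hindered termini and at high dilution. The C6/C7 configuration is decided in a macrocyclic transition state that has no element enforcing the cis lactone or its syn relation to C8. A1 itself needs a long linear sequence. The chosen plan replaces the ring closure by two five‑membered ring events and fixes C7 geometrically.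

**Alternative 2:** cut C1=C2 in a 1,2‑didehydro precursor. The forward key step is ring‑closing metathesis of dienone A3 to the cross‑conjugated dienone hemiketal A4, then saturation of C1=C2. Both alkenes of A3 are poor partners (a vinyl ketone and a vinyl group on a fully substituted carbinol), the ring is strained, and the later hydrogenation has to spare C4=C5 and the methylene lactone. The chosen plan brings C1–C2 in as the β‑carbons of the furan and hydrogenates them when no other reducible alkene is present.

**Alternative 3:** cut C2–C3 and re‑form C5–C10, the classical germacrane logic. The forward key step is an anionic oxy‑Cope rearrangement of divinylcyclohexanol A5 to cyclodecenone A6. The chair transition state places C3 and C6 trans on the new double bond. C10 emerges as a ketone, so the methyl group must be added later to a flexible ring without a controlling element. C3 still has to be oxidised, and A5 with five stereocentres is no simpler than the target.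

Key step: step 9

Assumption: (R)‑5‑(hydroxymethyl)furan‑2(5H)‑one 9 is bought, and the catalyst enantiomer written in step 3 is taken to give the C10 R adduct (its mirror image is used if the sense of induction is the other one).

## Route

Step 1
Reactants: 1 tert‑butyl 3‑oxobutanoate
Product: 2 tert‑butyl 2‑diazo‑3‑oxobutanoate
Conditions: 4‑acetamidobenzenesulfonyl azide, Et3N, MeCN, 0 °C to rt
Reagents that add atoms: 4‑acetamidobenzenesulfonyl azide, CC(=O)Nc1ccc(cc1)S(=O)(=O)N=[N+]=[N-]
Why: Regitz diazo transfer to the active methylene group of a β‑keto ester; the amine base is sufficient and the ester is not touched.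

Step 2
Reactants: 2 tert‑butyl 2‑diazo‑3‑oxobutanoate
Product: 3 tert‑butyl 3‑(tert‑butyldimethylsilyloxy)‑2‑diazobut‑3‑enoate
Conditions: TBSOTf, Et3N, CH2Cl2, 0 °C
Reagents that add atoms: tert‑butyldimethylsilyl trifluoromethanesulfonate, CC(C)(C)[Si](C)(C)OS(=O)(=O)C(F)(F)F
Why: Soft enolisation of the acetyl group and O‑silylation give the 2‑siloxyvinyl diazoacetate, the usual precursor of a donor–acceptor vinylcarbenoid.

Step 3
Reactants: 3 tert‑butyl 3‑(tert‑butyldimethylsilyloxy)‑2‑diazobut‑3‑enoate; 4 2‑methylfuran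
Product: 6 siloxy diene ester of the 8‑oxabicyclo[3.2.1]octadiene, via divinylcyclopropane 5 (not isolated)
Conditions: Rh2(S‑PTAD)4 (dirhodium tetrakis[(S)‑(1‑adamantyl)(phthalimido)acetate], 1 mol %), hexane, rt, slow addition of 3 to 4 (3 equiv)
Reagents that add atoms: none
Why: Dearomatising formal [4+3] cycloaddition: the rhodium vinylcarbenoid cyclopropanates the unsubstituted C=C bond of the furan and the cis‑divinylcyclopropane 5 undergoes Cope rearrangement through a boat transition state. The carbenoid carbon (C4) therefore ends next to the hydrogen‑bearing bridgehead C3 and the CH2 terminus (C9) next to the methyl‑bearing bridgehead C10. The chiral carboxylate ligands select the face of the carbenoid and so set C10, and with it C3.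

Step 4
Reactants: 6 siloxy diene ester
Product: 7 siloxy ene ester (C1–C2 saturated)
Conditions: H2 (1 atm), Pd/C, EtOAc, rt
Reagents that add atoms: none
Why: Heterogeneous hydrogenation saturates the strained disubstituted C1=C2 bond; the tetrasubstituted push–pull silyl enol ether is not reduced.

Step 5
Reactants: 7 siloxy ene ester
Product: 8 bicyclic β‑keto ester
Conditions: HF·pyridine, THF, 0 °C
Reagents that add atoms: none
Why: Fluoride cleaves the silyl enol ether to the β‑keto ester; the acidic medium avoids β‑elimination of the bridge oxygen from the enolate.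

Step 6
Reactants: 9 (R)‑5‑(hydroxymethyl)furan‑2(5H)‑one
Product: 10 butenolide triflate
Conditions: Tf2O, 2,6‑lutidine, CH2Cl2, −78 °C
Reagents that add atoms: trifluoromethanesulfonic anhydride, O=S(=O)(OS(=O)(=O)C(F)(F)F)C(F)(F)F
Why: O‑Sulfonylation of the primary alcohol at low temperature; C6 is not involved and the triflate is used at once.

Step 7
Reactants: 8 bicyclic β‑keto ester; 10 butenolide triflate
Product: 11 keto butenolide with quaternary C4
Conditions: NaH, THF, 0 °C; then 10, −40 to 0 °C
Reagents that add atoms: none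
Why: C‑Alkylation of the sodium enolate of the β‑keto ester by SN2 displacement at the primary triflate. The enolate is too weakly basic to remove the γ‑hydrogen of the butenolide, so C6 is retained. The electrophile enters anti to the two‑carbon bridge, but the configuration at C4 is lost later.

Step 8
Reactants: 11 keto butenolide
Product: 12 tricyclic tertiary alcohol
Conditions: SmI2 (2.5 equiv), THF/MeOH (20:1), −78 °C
Reagents that add atoms: none
Why: Ketyl–olefin reductive cyclisation (5‑exo‑trig): the ester‑chelated ketyl at C8 adds to the β‑carbon C7 of the butenolide, and the resulting α‑lactone radical is reduced and protonated. The two‑atom tether forces the new C7–C8 bond cis to the C6–C5 bond, so the lactone is cis‑fused and C7 is set from C6; the hydroxyl ends cis to the ester.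

Step 9
Reactants: 12 tricyclic tertiary alcohol
Product: 14 ten‑membered keto enoate lactone, via tertiary iodide 13 (not isolated)
Conditions: PhI(OAc)2, I2, CH2Cl2, visible light, rt; then 2,6‑lutidine, 40 °C
Reagents that add atoms: none
Why: The alcohol is converted into its hypoiodite (acetyl hypoiodite from PhI(OAc)2 and I2), whose O–I bond is cleaved by light to the C8 alkoxy radical. β‑Scission cuts C8–C4, the bond shared by the cyclopentane and the oxane ring, because only this cleavage gives a tertiary α‑ester radical and releases the strain of both fused rings; cleavage towards C7 or C9 would give an unstabilised radical. The C4 radical takes an iodine atom to give the tertiary α‑iodo ester 13, which loses HI towards C5 with the weak base, so that C8 becomes the ketone and C4=C5 the enoate. The closest known reaction type is the hypoiodite β‑fragmentation of fused bicyclic tertiary alcohols to medium‑ring ketones (radical ring expansion). No ring is closed: the seven‑membered carbocycle of the cycloadduct, the cyclopentane and the oxane merge into the ten‑membered carbocycle (nine‑membered oxacycle) by loss of their common bond. No stereocentre is formed; C3, C6, C7 and C10 are not touched and C4 and C8 become trigonal, so their configuration in 12 is irrelevant. The step needs regioselective scission (secured by the ester on C4), elimination towards C5 and not towards the oxygen‑bearing C3, and the geometry with C3 and C6 cis, the less strained arrangement in the nine‑membered oxacycle, reached by iodine‑atom equilibration under the conditions. The weak pyridine base is used because 14 is a β‑acyloxy ketone that a stronger base would open by β‑elimination.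

Step 10
Reactants: 14 ten‑membered keto enoate lactone
Product: 15 keto enoic acid
Conditions: CF3CO2H/CH2Cl2 (1:4), 0 °C
Reagents that add atoms: none
Why: Acidolysis of the tert‑butyl ester with loss of 2‑methylpropene; lactone, ketone and the bridging ether are stable to these conditions.

Step 11
Reactants: 15 keto enoic acid
Product: 17 diol (C15 alcohol and 8R alcohol), via mixed carbonic anhydride 16 (not isolated)
Conditions: i‑BuOCOCl, N‑methylmorpholine, THF, −15 °C; then NaBH4, THF/H2O, −15 to 0 °C
Reagents that add atoms: none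
Why: The mixed anhydride is reduced by borohydride to the allylic alcohol (1,2‑reduction) while lactone esters are not attacked at this temperature. The same reagent reduces the C8 ketone from the face opposite the adjacent cis‑fused lactone ring (anti to the C7–C11 bond), which should give the 8R alcohol with O8 syn to C11 and O6.

Step 12
Reactants: 17 diol
Product: 18 primary silyl ether
Conditions: TBDPSCl, imidazole, CH2Cl2, 0 °C
Reagents that add atoms: tert‑butyl(chloro)diphenylsilane, CC(C)(C)[Si](Cl)(c1ccccc1)c1ccccc1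
Why: The primary allylic hydroxyl is silylated much faster than the hindered secondary C8 hydroxyl; the bulky silyl ether is chosen to resist step 15.

Step 13
Reactants: 18 primary silyl ether
Product: 21 α‑methylene lactone alcohol, via Mannich base 19 (not isolated), via ammonium iodide 20 (not isolated)
Conditions: LiN(i‑Pr)2 (2.3 equiv), THF, −78 °C; CH2=NMe2+ I−, −78 to 0 °C; then MeI, MeOH, rt; aq NaHCO3, CH2Cl2
Reagents that add atoms: Eschenmoser's salt (N,N‑dimethylmethyleneiminium iodide), C=[N+](C)C.[I-]
Why: The dianion (C8 alkoxide and lactone enolate) undergoes Mannich aminomethylation at C11; quaternisation and base‑induced elimination of trimethylamine give the exocyclic methylene. No other ester is present at this stage, so enolisation is unambiguous.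

Step 14
Reactants: 21 α‑methylene lactone alcohol
Product: 22 isobutyrate (bridged ether with C3–H)
Conditions: (i‑PrCO)2O, Et3N, DMAP (cat.), CH2Cl2, 0 °C to rt
Reagents that add atoms: isobutyric anhydride, CC(C)C(=O)OC(=O)C(C)C
Why: Acyl‑transfer catalysed esterification of the secondary alcohol with retention at C8; the conditions are too mild to add to the methylene lactone irreversibly.

Step 15
Reactants: 22 isobutyrate
Product: 23 hemiketal silyl ether
Conditions: DDQ, CH2Cl2/pH 7 buffer (10:1), rt
Reagents that add atoms: water, O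
Why: Oxidative C–H cleavage of an allylic ether: DDQ abstracts hydride from C3–H, the only C–H that is both allylic to the electron‑rich C4=C5 bond and α to a dialkyl ether oxygen, and water adds to the oxocarbenium carbon. C3 stays tied to C10 through the bridge oxygen, so only the 3S hemiketal can form.

Step 16
Reactants: 23 hemiketal silyl ether
Product: 24 target CNP0282937.2
Conditions: HF·pyridine, pyridine/THF, 0 °C to rt
Reagents that add atoms: none
Why: Fluoride‑mediated cleavage of the silyl ether under weakly acidic conditions that spare the methylene lactone, the isobutyrate and the hemiketal.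

## Compound list

1 | tert‑butyl 3‑oxobutanoate | CC(=O)CC(=O)OC(C)(C)C | starting material
2 | tert‑butyl 2‑diazo‑3‑oxobutanoate | CC(=O)C(=[N+]=[N-])C(=O)OC(C)(C)C | intermediate
3 | tert‑butyl 3‑[(tert‑butyldimethylsilyl)oxy]‑2‑diazobut‑3‑enoate | C=C(O[Si](C)(C)C(C)(C)C)C(=[N+]=[N-])C(=O)OC(C)(C)C | intermediate
4 | 2‑methylfuran | Cc1ccco1 | starting material
5 | tert‑butyl 6‑[1‑(tert‑butyldimethylsilyloxy)ethenyl]‑3‑methyl‑2‑oxabicyclo[3.1.0]hex‑3‑ene‑6‑carboxylate (siloxyvinyl group cis to the dihydrofuran ring) | CC1=C[C@@H]2[C@H](O1)[C@]2(C(=O)OC(C)(C)C)C(=C)O[Si](C)(C)C(C)(C)C | intermediate (not isolated)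
6 | tert‑butyl (1S,5S)‑3‑[(tert‑butyldimethylsilyl)oxy]‑5‑methyl‑8‑oxabicyclo[3.2.1]octa‑2,6‑diene‑2‑carboxylate | CC(C)(C)OC(=O)C1=C(O[Si](C)(C)C(C)(C)C)C[C@@]2(C)C=C[C@@H]1O2 | intermediate
7 | tert‑butyl (1S,5R)‑3‑[(tert‑butyldimethylsilyl)oxy]‑5‑methyl‑8‑oxabicyclo[3.2.1]oct‑2‑ene‑2‑carboxylate | CC(C)(C)OC(=O)C1=C(O[Si](C)(C)C(C)(C)C)C[C@@]2(C)CC[C@@H]1O2 | intermediate
8 | tert‑butyl (1S,5R)‑5‑methyl‑3‑oxo‑8‑oxabicyclo[3.2.1]octane‑2‑carboxylate (C2 epimers and enol) | CC(C)(C)OC(=O)C1C(=O)C[C@@]2(C)CC[C@@H]1O2 | intermediate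
9 | (R)‑5‑(hydroxymethyl)furan‑2(5H)‑one | O=C1O[C@H](C=C1)CO | starting material
10 | [(2R)‑5‑oxo‑2,5‑dihydrofuran‑2‑yl]methyl trifluoromethanesulfonate | O=C1O[C@H](C=C1)COS(=O)(=O)C(F)(F)F | intermediate
11 | tert‑butyl (1S,2R,5R)‑5‑methyl‑3‑oxo‑2‑{[(2S)‑5‑oxo‑2,5‑dihydrofuran‑2‑yl]methyl}‑8‑oxabicyclo[3.2.1]octane‑2‑carboxylate | CC(C)(C)OC(=O)[C@@]1(C[C@@H]2OC(=O)C=C2)C(=O)C[C@@]3(C)CC[C@@H]1O3 | intermediate
12 | tricyclic tertiary alcohol: cyclopentane annulated across C4–C8 of the oxabicycle, cis‑fused γ‑lactone at C6–C7, tert‑butyl ester on C4, hydroxyl on C8 (target locants 3S,4R,6S,7S,8R,10R) | C1C(=O)O[C@H]2C[C@@]4(C(=O)OC(C)(C)C)[C@@H]3CC[C@](C)(C[C@@]4(O)[C@@H]12)O3 | intermediate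
13 | tert‑butyl (1S,4S,8S,11R)‑2‑iodo‑11‑methyl‑6,9‑dioxo‑5,14‑dioxatricyclo[9.2.1.0^{4,8}]tetradecane‑2‑carboxylate (C2 epimers) | C1C(=O)O[C@H]2CC(I)(C(=O)OC(C)(C)C)[C@@H]3CC[C@](C)(CC(=O)[C@@H]12)O3 | intermediate (not isolated)
14 | tert‑butyl (1S,2E,4S,8S,11R)‑11‑methyl‑6,9‑dioxo‑5,14‑dioxatricyclo[9.2.1.0^{4,8}]tetradec‑2‑ene‑2‑carboxylate | C1C(=O)O[C@H]2/C=C(/C(=O)OC(C)(C)C)[C@@H]3CC[C@](C)(CC(=O)[C@@H]12)O3 | intermediate
15 | (1S,2E,4S,8S,11R)‑11‑methyl‑6,9‑dioxo‑5,14‑dioxatricyclo[9.2.1.0^{4,8}]tetradec‑2‑ene‑2‑carboxylic acid | C1C(=O)O[C@H]2/C=C(/C(=O)O)[C@@H]3CC[C@](C)(CC(=O)[C@@H]12)O3 | intermediate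
16 | isobutyl carbonic anhydride of acid 15 | C1C(=O)O[C@H]2/C=C(/C(=O)OC(=O)OCC(C)C)[C@@H]3CC[C@](C)(CC(=O)[C@@H]12)O3 | intermediate (not isolated)
17 | (1S,2Z,4S,8R,9R,11R)‑9‑hydroxy‑2‑(hydroxymethyl)‑11‑methyl‑5,14‑dioxatricyclo[9.2.1.0^{4,8}]tetradec‑2‑en‑6‑one | C1C(=O)O[C@H]2/C=C(/CO)[C@@H]3CC[C@](C)(C[C@@H](O)[C@@H]12)O3 | intermediate
18 | (1S,2Z,4S,8R,9R,11R)‑2‑{[(tert‑butyldiphenylsilyl)oxy]methyl}‑9‑hydroxy‑11‑methyl‑5,14‑dioxatricyclo[9.2.1.0^{4,8}]tetradec‑2‑en‑6‑one | C1C(=O)O[C@H]2/C=C(/CO[Si](c4ccccc4)(c5ccccc5)C(C)(C)C)[C@@H]3CC[C@](C)(C[C@@H](O)[C@@H]12)O3 | intermediate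
19 | 7‑[(dimethylamino)methyl] derivative of 18 (C7 epimers) | CN(C)CC1C(=O)O[C@H]2/C=C(/CO[Si](c4ccccc4)(c5ccccc5)C(C)(C)C)[C@@H]3CC[C@](C)(C[C@@H](O)[C@@H]12)O3 | intermediate (not isolated)
20 | trimethylammonium iodide of 19 | C[N+](C)(C)CC1C(=O)O[C@H]2/C=C(/CO[Si](c4ccccc4)(c5ccccc5)C(C)(C)C)[C@@H]3CC[C@](C)(C[C@@H](O)[C@@H]12)O3.[I-] | intermediate (not isolated)
21 | (1S,2Z,4S,8R,9R,11R)‑2‑{[(tert‑butyldiphenylsilyl)oxy]methyl}‑9‑hydroxy‑11‑methyl‑7‑methylidene‑5,14‑dioxatricyclo[9.2.1.0^{4,8}]tetradec‑2‑en‑6‑one | C=C1C(=O)O[C@H]2/C=C(/CO[Si](c4ccccc4)(c5ccccc5)C(C)(C)C)[C@@H]3CC[C@](C)(C[C@@H](O)[C@@H]12)O3 | intermediate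
22 | (1S,2Z,4S,8R,9R,11R)‑2‑{[(tert‑butyldiphenylsilyl)oxy]methyl}‑11‑methyl‑7‑methylidene‑6‑oxo‑5,14‑dioxatricyclo[9.2.1.0^{4,8}]tetradec‑2‑en‑9‑yl 2‑methylpropanoate | C=C1C(=O)O[C@H]2/C=C(/CO[Si](c4ccccc4)(c5ccccc5)C(C)(C)C)[C@@H]3CC[C@](C)(C[C@@H](OC(=O)C(C)C)[C@@H]12)O3 | intermediate
23 | (1S,2Z,4S,8R,9R,11R)‑2‑{[(tert‑butyldiphenylsilyl)oxy]methyl}‑1‑hydroxy‑11‑methyl‑7‑methylidene‑6‑oxo‑5,14‑dioxatricyclo[9.2.1.0^{4,8}]tetradec‑2‑en‑9‑yl 2‑methylpropanoate | C=C1C(=O)O[C@H]2/C=C(/CO[Si](c4ccccc4)(c5ccccc5)C(C)(C)C)[C@]3(O)CC[C@](C)(C[C@@H](OC(=O)C(C)C)[C@@H]12)O3 | intermediate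
24 | (1S,2Z,4S,8R,9R,11R)‑1‑hydroxy‑2‑(hydroxymethyl)‑11‑methyl‑7‑methylidene‑6‑oxo‑5,14‑dioxatricyclo[9.2.1.0^{4,8}]tetradec‑2‑en‑9‑yl 2‑methylpropanoate (CNP0282937.2) | C=C1C(=O)O[C@H]2/C=C(/CO)[C@]3(O)CC[C@](C)(C[C@@H](OC(=O)C(C)C)[C@@H]12)O3 | target

## Step count and least certain steps

Total step count: 16. Longest linear sequence: 15 (steps 1–5 and 7–16; step 6 prepares the second building block).

**Step 9 (key step).** What may go wrong: competing 1,5‑hydrogen abstraction by the alkoxy radical, elimination of HI towards C3, or base‑induced β‑elimination of the lactone oxygen from the β‑acyloxy ketone product. Fallback from 12 to 14 by ionic chemistry: potassium hexamethyldisilazide at low temperature triggers the retro‑Claisen ring expansion of the β‑hydroxy ester. The ester enolate released at C4 is trapped with PhSeBr as the α‑phenylselanyl ester F9. Oxidation with H2O2 gives the selenoxide F10, which eliminates towards C5 (away from the ether carbon) to give 14.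

**Step 3.** What may go wrong: low facial selectivity at the carbenoid, cyclopropanation of the methyl‑substituted double bond, or ring opening of the furan instead of Cope rearrangement. Fallback from 4 to 8 by the classical oxyallyl route: 2‑methylfuran and 1,1,3,3‑tetrabromoacetone with zinc–copper couple give the dibromo cycloadduct F1. Reductive debromination gives racemic 1‑methyl‑8‑oxabicyclo[3.2.1]oct‑6‑en‑3‑one F2 and hydrogenation the saturated ketone F3. Kinetic enolisation on the side away from the methyl bridgehead and acylation with tert‑butyl imidazole‑1‑carboxylate give racemic 8, which is separated by chromatography on a chiral phase into 8 and its mirror image ent‑8 F4.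

**Step 7.** What may go wrong: O‑alkylation of the enolate, or elimination of the triflate to the 5‑methylenefuranone followed by conjugate re‑addition, which would erase C6. Fallback from 8 to 11 that builds the butenolide after the C–C bond: alkylation of 8 with purchased (R)‑4‑(iodomethyl)‑2,2‑dimethyl‑1,3‑dioxolane (Cs2CO3, DMF) gives acetonide F5. Aqueous acetic acid gives diol F6, and selective oxidation of the primary alcohol (TEMPO, PhI(OAc)2) the hydroxy aldehyde F7. Still–Gennari olefination gives the (Z)‑hydroxy enoate F8, which lactonises to 11.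

**Step 11.** What may go wrong: poor facial selectivity at C8, or migration of the lactone from O6 to the new cis hydroxyl on O8. Fallback from 14 to 17 under reagent control: Corey–Bakshi–Shibata reduction of the ketone of 14, with the oxazaborolidine enantiomer matched to the 8R alcohol, gives hydroxy ester F11. Acidolysis gives hydroxy acid F12, and mixed‑anhydride reduction as in step 11 gives 17.

**Step 15.** What may go wrong: competing hydride abstraction at C15 with loss of the silyl ether, or insufficient overlap of the bridgehead C–H bond with the alkene. Fallback from 22 to 23 by radical allylic oxidation: Rh2(cap)4 (dirhodium tetrakis(caprolactamate)) with tert‑butyl hydroperoxide abstracts the same weakest C–H bond and gives the tert‑butyl peroxy ketal F13, which is hydrolysed to 23 with pyridinium p‑toluenesulfonate in wet acetone.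

## Further compounds

F1 | step 3 | 2,4‑dibromo‑1‑methyl‑8‑oxabicyclo[3.2.1]oct‑6‑en‑3‑one (racemic, bromide epimers) | CC12C=CC(O1)C(Br)C(=O)C2Br
F2 | step 3 | rac‑1‑methyl‑8‑oxabicyclo[3.2.1]oct‑6‑en‑3‑one | CC12C=CC(O1)CC(=O)C2
F3 | step 3 | rac‑1‑methyl‑8‑oxabicyclo[3.2.1]octan‑3‑one | CC12CCC(O1)CC(=O)C2
F4 | step 3 | tert‑butyl (1R,5S)‑5‑methyl‑3‑oxo‑8‑oxabicyclo[3.2.1]octane‑2‑carboxylate (ent‑8) | CC(C)(C)OC(=O)C1C(=O)C[C@]2(C)CC[C@H]1O2
F5 | step 7 | tert‑butyl (1S,2R,5R)‑2‑{[(4S)‑2,2‑dimethyl‑1,3‑dioxolan‑4‑yl]methyl}‑5‑methyl‑3‑oxo‑8‑oxabicyclo[3.2.1]octane‑2‑carboxylate | CC(C)(C)OC(=O)[C@@]1(C[C@H]2COC(C)(C)O2)C(=O)C[C@@]3(C)CC[C@@H]1O3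
F6 | step 7 | tert‑butyl (1S,2R,5R)‑2‑[(2S)‑2,3‑dihydroxypropyl]‑5‑methyl‑3‑oxo‑8‑oxabicyclo[3.2.1]octane‑2‑carboxylate | CC(C)(C)OC(=O)[C@@]1(C[C@H](O)CO)C(=O)C[C@@]2(C)CC[C@@H]1O2
F7 | step 7 | tert‑butyl (1S,2R,5R)‑2‑[(2S)‑2‑hydroxy‑3‑oxopropyl]‑5‑methyl‑3‑oxo‑8‑oxabicyclo[3.2.1]octane‑2‑carboxylate | CC(C)(C)OC(=O)[C@@]1(C[C@H](O)C=O)C(=O)C[C@@]2(C)CC[C@@H]1O2
F8 | step 7 | tert‑butyl (1S,2R,5R)‑2‑[(2S,3Z)‑2‑hydroxy‑5‑methoxy‑5‑oxopent‑3‑en‑1‑yl]‑5‑methyl‑3‑oxo‑8‑oxabicyclo[3.2.1]octane‑2‑carboxylate | CC(C)(C)OC(=O)[C@@]1(C[C@H](O)/C=C\C(=O)OC)C(=O)C[C@@]2(C)CC[C@@H]1O2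
F9 | step 9 | tert‑butyl (1S,4S,8S,11R)‑11‑methyl‑6,9‑dioxo‑2‑(phenylselanyl)‑5,14‑dioxatricyclo[9.2.1.0^{4,8}]tetradecane‑2‑carboxylate (C2 epimers) | C1C(=O)O[C@H]2CC([Se]c4ccccc4)(C(=O)OC(C)(C)C)[C@@H]3CC[C@](C)(CC(=O)[C@@H]12)O3
F10 | step 9 | selenoxide of F9 | C1C(=O)O[C@H]2CC([Se](=O)c4ccccc4)(C(=O)OC(C)(C)C)[C@@H]3CC[C@](C)(CC(=O)[C@@H]12)O3
F11 | step 11 | tert‑butyl (1S,2E,4S,8R,9R,11R)‑9‑hydroxy‑11‑methyl‑6‑oxo‑5,14‑dioxatricyclo[9.2.1.0^{4,8}]tetradec‑2‑ene‑2‑carboxylate | C1C(=O)O[C@H]2/C=C(/C(=O)OC(C)(C)C)[C@@H]3CC[C@](C)(C[C@@H](O)[C@@H]12)O3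
F12 | step 11 | (1S,2E,4S,8R,9R,11R)‑9‑hydroxy‑11‑methyl‑6‑oxo‑5,14‑dioxatricyclo[9.2.1.0^{4,8}]tetradec‑2‑ene‑2‑carboxylic acid | C1C(=O)O[C@H]2/C=C(/C(=O)O)[C@@H]3CC[C@](C)(C[C@@H](O)[C@@H]12)O3
F13 | step 15 | 1‑(tert‑butylperoxy) analogue of 23 (tert‑butyl peroxy ketal at C3) | C=C1C(=O)O[C@H]2/C=C(/CO[Si](c4ccccc4)(c5ccccc5)C(C)(C)C)[C@]3(OOC(C)(C)C)CC[C@](C)(C[C@@H](OC(=O)C(C)C)[C@@H]12)O3
A1 | alternative 1 | seco (Z)‑enal allylic bromide: C3 methyl ketal of the tetrahydrofuran, C6 aldehyde, C8 isobutyrate, methyl (Z)‑2‑(bromomethyl)alk‑2‑enoate terminus | O=C/C=C(/CO[Si](C)(C)C(C)(C)C)[C@]1(OC)CC[C@](C)(C[C@@H](OC(=O)C(C)C)/C=C(\CBr)C(=O)OC)O1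
A2 | alternative 1 | macrocyclisation product: C3 methyl ketal and C15 tert‑butyldimethylsilyl ether of the target | C=C1C(=O)O[C@H]2/C=C(/CO[Si](C)(C)C(C)(C)C)[C@]3(OC)CC[C@](C)(C[C@@H](OC(=O)C(C)C)[C@@H]12)O3
A3 | alternative 2 | seco dienone: vinyl ketone at C3 and vinyl carbinol at C10 on the preformed lactone | C=CC(=O)/C(CO[Si](C)(C)C(C)(C)C)=C\[C@@H]1OC(=O)C(=C)[C@@H]1[C@H](OC(=O)C(C)C)C[C@](C)(O)C=C
A4 | alternative 2 | 1,2‑didehydro hemiketal (C15 tert‑butyldimethylsilyl ether) from ring‑closing metathesis | C=C1C(=O)O[C@H]2/C=C(/CO[Si](C)(C)C(C)(C)C)[C@]3(O)C=C[C@](C)(C[C@@H](OC(=O)C(C)C)[C@@H]12)O3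
A5 | alternative 3 | 1‑vinyl‑2‑alkenylcyclohexanol (ring C5–C10) carrying the cis‑fused lactone and the C8 silyl ether | C=C[C@@]1(O)C[C@@H](O[Si](C)(C)C(C)(C)C)[C@H]2CC(=O)O[C@H]2[C@@H]1/C(CO[Si](C)(C)C(C)(C)C)=C/OC
A6 | alternative 3 | oxy‑Cope product: cyclodec‑4‑ene with C10 ketone, C3 methyl ether, C3 and C6 trans on the double bond | O=C1CCC(OC)/C(CO[Si](C)(C)C(C)(C)C)=C/[C@@H]2OC(=O)C[C@@H]2[C@H](O[Si](C)(C)C(C)(C)C)C1
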